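## Retrosynthetic overview

- Feature: in the cyclohexene (C1 quaternary with methyl and styryl, C2, C3, C4 methyl-bearing, C4=C5, C6 carrying the coumarin-8-yl ring), the styryl carbon on C1 and the alkene carbon C5 on C6 can be paired as the two sp2 carbons of a cyclobutene whose sp3 carbons are C1 and C6.
- Disconnections: (a) the aryl–vinyl bond of the styryl unit (Heck coupling with 8-iodo-5,7-dimethoxycoumarin); (b) the pyranone ring B of the C6 coumarin (phenol, ortho-formylation, Wittig lactonisation), done before the Heck step so that the acid step precedes the acid-sensitive trioxygenated styrene; (c) C4=C5 together with the cyclobutene C=C, by ring-rearrangement metathesis of cyclobutene 18.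
- Cyclobutene 18 comes from (E)-alkene 8 by an auxiliary-controlled keteniminium [2+2] that sets both stereocentres, then Shapiro reaction, ketal hydrolysis and methylenation; 8 comes from ketal-protected hex-5-yn-2-one by carboalumination and Negishi coupling with aryl iodide 4.
- Ring order: cyclobutane (step 6), cyclohexene at the expense of the four-membered ring (step 11), pyranone ring B (step 14); the second coumarin enters intact (step 16).

Key step: step 11

Assumption on regiochemistry: in step 6 the iminium carbon is taken to bond to the methyl-bearing alkene carbon (closure through the aryl-stabilised benzylic cation), giving 13; the regioisomeric cyclobutanone would give the same cyclobutene 16 in step 8.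

Assumption on induction: one enantiomer of the auxiliary is taken to deliver the (2S,3S) ketone; it is identified in a first screen, and the route is written for it.

## Route

Step 1
Reactants: 1 3,5-dimethoxyphenol
Product: 2 1,3-dimethoxy-5-(methoxymethoxy)benzene
Conditions: NaH, MOMCl, THF, 0 → 20 °C
Reagents that add atoms: chloromethyl methyl ether, COCCl
Why: O-alkylation of the sodium phenoxide with chloromethyl methyl ether (Williamson-type methoxymethyl protection) is clean for an unhindered phenol and installs the group that directs the lithiation of step 2.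

Step 2
Reactants: 2 1,3-dimethoxy-5-(methoxymethoxy)benzene
Product: 4 2-iodo-1,5-dimethoxy-3-(methoxymethoxy)benzene, via aryllithium 3 (not isolated)
Conditions: n-BuLi, TMEDA, THF, 0 °C; then I2, −78 → 20 °C
Reagents that add atoms: iodine, II
Why: Directed ortho-metalation removes the ring hydrogen flanked by the chelating methoxymethoxy group and a methoxy group (two equivalent sites, favoured over the site between the two methoxy groups), and iodine traps the aryllithium.

Step 3
Reactants: 5 hex-5-yn-2-one
Product: 6 2-(but-3-yn-1-yl)-2-methyl-1,3-dioxolane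
Conditions: HOCH2CH2OH, p-TsOH·H2O (cat.), benzene, reflux, Dean–Stark trap
Reagents that add atoms: ethylene glycol, OCCO
Why: Acid-catalysed ketalisation with azeotropic removal of water masks the ketone as a dioxolane that should tolerate the organoaluminium, organolithium and keteniminium reagents of steps 4 to 8, and the terminal alkyne is untouched.

Step 4
Reactants: 6 2-(but-3-yn-1-yl)-2-methyl-1,3-dioxolane, 4 2-iodo-1,5-dimethoxy-3-(methoxymethoxy)benzene
Product: 8 2-{(3E)-4-[2,4-dimethoxy-6-(methoxymethoxy)phenyl]-3-methylbut-3-en-1-yl}-2-methyl-1,3-dioxolane, via alkenylalane 7 (not isolated)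
Conditions: Me3Al (3 equiv), Cp2ZrCl2 (0.25 equiv), CH2Cl2, 0 → 20 °C; evaporate excess Me3Al; then 4, Pd(P(t-Bu)3)2 (5 mol%), ZnCl2 (cocatalyst), THF, 40 °C
Reagents that add atoms: trimethylaluminium, C[Al](C)C
Why: Zirconium-catalysed carboalumination adds methyl and aluminium syn across the terminal alkyne with methyl on the internal carbon, and the Negishi cross-coupling of the alkenylalane with iodide 4 proceeds with retention, so the aryl group ends cis to the new methyl group, which is the (E)-alkene.

Step 5
Reactants: 9 trans-2,5-dimethylpyrrolidine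
Product: 10 1-(trans-2,5-dimethylpyrrolidin-1-yl)ethan-1-one
Conditions: Ac2O, Et3N, CH2Cl2, 0 → 20 °C
Reagents that add atoms: acetic anhydride, CC(=O)OC(C)=O
Why: N-acetylation of the secondary amine gives the C2-symmetric tertiary acetamide that is the precursor of the chiral keteniminium salt.

Step 6
Reactants: 8 2-{(3E)-4-[2,4-dimethoxy-6-(methoxymethoxy)phenyl]-3-methylbut-3-en-1-yl}-2-methyl-1,3-dioxolane, 10 1-(trans-2,5-dimethylpyrrolidin-1-yl)ethan-1-one (enantiomer giving the (2S,3S) ketone)
Product: 13 (2S,3S)-3-[2,4-dimethoxy-6-(methoxymethoxy)phenyl]-2-methyl-2-[2-(2-methyl-1,3-dioxolan-2-yl)ethyl]cyclobutan-1-one, via keteniminium triflate 11 (not isolated), via cyclobutaniminium triflate 12 (not isolated)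
Conditions: 10, Tf2O, 2,4,6-collidine, ClCH2CH2Cl, −20 °C; then 8, −20 → 25 °C; then aq. NaHCO3, 25 °C
Reagents that add atoms: water, O
Why: Keteniminium–alkene [2+2] cycloaddition: the salt preformed from 10 (so that no free triflic anhydride meets the arene or the acetals) should add to the electron-rich alkene suprafacially and carry the (E) geometry into the cis aryl/methyl relationship, the C2-symmetric trans-dimethylpyrrolidinium unit leaves one unhindered approach of the alkene and so sets the absolute configuration of both new stereocentres, and bicarbonate hydrolysis of the iminium salt frees the ketone and the auxiliary without touching the ketal or the methoxymethyl ether.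

Step 7
Reactants: 13 (2S,3S)-3-[2,4-dimethoxy-6-(methoxymethoxy)phenyl]-2-methyl-2-[2-(2-methyl-1,3-dioxolan-2-yl)ethyl]cyclobutan-1-one
Product: 14 N'-{(2S,3R)-3-[2,4-dimethoxy-6-(methoxymethoxy)phenyl]-2-methyl-2-[2-(2-methyl-1,3-dioxolan-2-yl)ethyl]cyclobutylidene}-4-methylbenzenesulfonohydrazide
Conditions: TsNHNH2, MeOH, 25 °C
Reagents that add atoms: p-toluenesulfonyl hydrazide, Cc1ccc(cc1)S(=O)(=O)NN
Why: Hydrazone condensation of the strained, electrophilic cyclobutanone needs no acid catalyst, so the dioxolane survives, and neither stereocentre can epimerise (one is quaternary, the other is not alpha to the carbonyl; the change of one descriptor is only a change of CIP priorities).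

Step 8
Reactants: 14 N'-{(2S,3R)-3-[2,4-dimethoxy-6-(methoxymethoxy)phenyl]-2-methyl-2-[2-(2-methyl-1,3-dioxolan-2-yl)ethyl]cyclobutylidene}-4-methylbenzenesulfonohydrazide
Product: 16 2-{2-[(1R,4R)-4-[2,4-dimethoxy-6-(methoxymethoxy)phenyl]-1-methylcyclobut-2-en-1-yl]ethyl}-2-methyl-1,3-dioxolane, via cyclobutenyllithium 15 (not isolated)
Conditions: n-BuLi (4.5 equiv), TMEDA, THF, −78 → 0 °C; then H2O, 0 °C
Reagents that add atoms: none
Why: Shapiro reaction: deprotonation at N–H and at the only alpha-CH2, then loss of sulfinate and nitrogen, gives the cyclobutenyllithium that water protonates to the cyclobutene, the stereocentres are not involved, and any lithiation of the arene between its oxygen substituents (hence the excess base) is simply reversed by the aqueous quench.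

Step 9
Reactants: 16 2-{2-[(1R,4R)-4-[2,4-dimethoxy-6-(methoxymethoxy)phenyl]-1-methylcyclobut-2-en-1-yl]ethyl}-2-methyl-1,3-dioxolane
Product: 17 4-{(1R,4R)-4-[2,4-dimethoxy-6-(methoxymethoxy)phenyl]-1-methylcyclobut-2-en-1-yl}butan-2-one
Conditions: p-TsOH·H2O (10 mol%), acetone/H2O (10:1), 20 °C
Reagents that add atoms: water, O
Why: Acid-catalysed hydrolysis (transketalisation) of the dioxolane of an unhindered dialkyl ketone should proceed at room temperature, where the aryl methoxymethyl ether is retained and the 3-arylcyclobutene does not yet undergo thermal electrocyclic ring opening.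

Step 10
Reactants: 17 4-{(1R,4R)-4-[2,4-dimethoxy-6-(methoxymethoxy)phenyl]-1-methylcyclobut-2-en-1-yl}butan-2-one
Product: 18 (3R,4R)-3-[2,4-dimethoxy-6-(methoxymethoxy)phenyl]-4-methyl-4-(3-methylbut-3-en-1-yl)cyclobut-1-ene (aryl cis to methyl)
Conditions: Ph3PCH3Br, KOt-Bu, THF, 0 → 20 °C
Reagents that add atoms: methyltriphenylphosphonium bromide, C[P+](c1ccccc1)(c1ccccc1)c1ccccc1.[Br-]
Why: Wittig methylenation of the methyl ketone with the non-stabilised ylide gives the 1,1-disubstituted alkene at or below room temperature, and the molecule has no enolisable stereocentre.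

Step 11
Reactants: 18 (3R,4R)-3-[2,4-dimethoxy-6-(methoxymethoxy)phenyl]-4-methyl-4-(3-methylbut-3-en-1-yl)cyclobut-1-ene
Product: 19 (3R,4R)-3-[2,4-dimethoxy-6-(methoxymethoxy)phenyl]-4-ethenyl-1,4-dimethylcyclohex-1-ene (aryl cis to vinyl)
Conditions: second-generation Hoveyda–Grubbs catalyst RuCl2(H2IMes)(=CH-C6H4-2-O-i-Pr) (5 mol%), C2H4 (1 atm), CH2Cl2 (0.01 M), 20 °C; then argon purge, 35 °C
Reagents that add atoms: ethylene, C=C
Why: The ruthenium methylidene formed from the catalyst and ethylene adds to the strained cyclobutene double bond with the metal on the carbon remote from the quaternary centre (the future C5); cycloreversion leaves the methylene on the carbon next to C1 (the future vinyl group), and the C5 alkylidene then adds to the tethered 1,1-disubstituted alkene and cycloreverts to form C4=C5 and return the methylidene. The closest known reaction type is ring-rearrangement metathesis (ring-opening/ring-closing metathesis) of alkenyl-tethered cyclobutenes to vinyl-substituted cyclohexenes. The six-membered ring closes by ring-closing metathesis through a ruthenacyclobutane that joins C5 to C4, which places the trisubstituted alkene inside the ring. No stereocentre is formed, and C1 and C6 never belong to a metallacycle, so the configuration from step 6 is carried over; the cis aryl/methyl relationship of the cyclobutene becomes the cis aryl/vinyl relationship of the cyclohexene because the tether carbon replaces the alkene carbon as ring member at C1. The step needs regioselective loading of ruthenium on C5, since an alkylidene on the carbon beside C1 would close a five-membered ring; the fully substituted C1 shields its neighbour, the gem-disubstituted side-chain alkene is too unreactive to initiate, and any alkylidene capped by ethylene gives the acyclic triene, which re-enters through its less hindered vinyl group on C6. Dilution and ethylene suppress ring-opening oligomerisation, and the mixture is kept at room temperature until the cyclobutene is consumed because the 3-arylcyclobutene is prone to thermal ring opening.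

Step 12
Reactants: 19 (3R,4R)-3-[2,4-dimethoxy-6-(methoxymethoxy)phenyl]-4-ethenyl-1,4-dimethylcyclohex-1-ene
Product: 20 2-[(1R,6R)-6-ethenyl-3,6-dimethylcyclohex-2-en-1-yl]-3,5-dimethoxyphenol
Conditions: HCl (1 M in MeOH), 20 °C
Reagents that add atoms: none
Why: Acid-catalysed acetal exchange with methanol removes the aryl methoxymethyl ether as dimethoxymethane under conditions too mild to protonate the trisubstituted or the vinyl alkene.

Step 13
Reactants: 20 2-[(1R,6R)-6-ethenyl-3,6-dimethylcyclohex-2-en-1-yl]-3,5-dimethoxyphenol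
Product: 21 3-[(1R,6R)-6-ethenyl-3,6-dimethylcyclohex-2-en-1-yl]-2-hydroxy-4,6-dimethoxybenzaldehyde
Conditions: MgCl2, Et3N, (CH2O)n, MeCN, 80 °C
Reagents that add atoms: paraformaldehyde (as formaldehyde), C=O
Why: Magnesium-mediated ortho-formylation (Casnati–Skattebøl reaction): the magnesium phenoxide delivers formaldehyde to the only free ortho position and a second formaldehyde oxidises the benzylic alkoxide to the aldehyde, so the position between the two methoxy groups is not attacked.

Step 14
Reactants: 21 3-[(1R,6R)-6-ethenyl-3,6-dimethylcyclohex-2-en-1-yl]-2-hydroxy-4,6-dimethoxybenzaldehyde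
Product: 23 8-[(1R,6R)-6-ethenyl-3,6-dimethylcyclohex-2-en-1-yl]-5,7-dimethoxy-2H-chromen-2-one, via aryl ester ylide 22 (not isolated)
Conditions: Ph3P=C=C=O, toluene, 90 °C
Reagents that add atoms: (triphenylphosphoranylidene)ketene, O=C=C=P(c1ccccc1)(c1ccccc1)c1ccccc1
Why: The phenol adds to the ketene carbon to give an aryl ester ylide that undergoes intramolecular Wittig olefination with the ortho aldehyde, which closes the pyranone ring with the required cis double bond well below the temperature at which the 1,5-diene of the cyclohexene could undergo Cope rearrangement.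

Step 15
Reactants: 24 5,7-dimethoxy-2H-chromen-2-one
Product: 25 8-iodo-5,7-dimethoxy-2H-chromen-2-one
Conditions: NIS, CF3CO2H (cat.), MeCN, 20 °C
Reagents that add atoms: N-iodosuccinimide, O=C1CCC(=O)N1I
Why: Electrophilic aromatic iodination should occur at C8, which is activated by the 7-methoxy group (ortho), the 5-methoxy group (para) and the ring oxygen (ortho) and is less crowded than C6; any 6-iodo isomer is removed by crystallisation.

Step 16
Reactants: 23 8-[(1R,6R)-6-ethenyl-3,6-dimethylcyclohex-2-en-1-yl]-5,7-dimethoxy-2H-chromen-2-one, 25 8-iodo-5,7-dimethoxy-2H-chromen-2-one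
Product: 26 8-[(E)-2-[(1R,2R)-2-(5,7-dimethoxy-2-oxo-2H-chromen-8-yl)-1,4-dimethylcyclohex-3-en-1-yl]ethenyl]-5,7-dimethoxy-2H-chromen-2-one
Conditions: Pd(OAc)2 (10 mol%), n-Bu4NCl, NaHCO3, DMF, 85 °C
Reagents that add atoms: none
Why: Mizoroki–Heck reaction under ligand-free phase-transfer conditions: the arylpalladium iodide adds to the terminal carbon of the vinyl group and, because C1 is quaternary, beta-hydride elimination can only use the benzylic hydrogen, which gives the (E)-styrene without double-bond migration, while the ring alkene and the coumarin double bonds are too hindered or too electron-poor to compete.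

## Compound list

1 | 3,5-dimethoxyphenol | COc1cc(O)cc(OC)c1 | starting material
2 | 1,3-dimethoxy-5-(methoxymethoxy)benzene | COCOc1cc(OC)cc(OC)c1 | intermediate
3 | [2,4-dimethoxy-6-(methoxymethoxy)phenyl]lithium | [Li]c1c(OC)cc(OC)cc1OCOC | intermediate (not isolated)
4 | 2-iodo-1,5-dimethoxy-3-(methoxymethoxy)benzene | COCOc1cc(OC)cc(OC)c1I | intermediate
5 | hex-5-yn-2-one | CC(=O)CCC#C | starting material
6 | 2-(but-3-yn-1-yl)-2-methyl-1,3-dioxolane | CC1(CCC#C)OCCO1 | intermediate
7 | dimethyl[(1E)-2-methyl-4-(2-methyl-1,3-dioxolan-2-yl)but-1-en-1-yl]alumane | CC1(CC/C(C)=C/[Al](C)C)OCCO1 | intermediate (not isolated)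
8 | 2-{(3E)-4-[2,4-dimethoxy-6-(methoxymethoxy)phenyl]-3-methylbut-3-en-1-yl}-2-methyl-1,3-dioxolane | CC1(CC/C(C)=C/c2c(OCOC)cc(OC)cc2OC)OCCO1 | intermediate
9 | trans-2,5-dimethylpyrrolidine (single enantiomer; configuration of the auxiliary not encoded in the SMILES of 9 to 12) | CC1CCC(C)N1 | starting material
10 | 1-(trans-2,5-dimethylpyrrolidin-1-yl)ethan-1-one | CC(=O)N1C(C)CCC1C | intermediate
11 | trans-1-ethenylidene-2,5-dimethylpyrrolidin-1-ium trifluoromethanesulfonate | C=C=[N+]1C(C)CCC1C.[O-]S(=O)(=O)C(F)(F)F | intermediate (not isolated)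
12 | cyclobutaniminium triflate of 13 with trans-2,5-dimethylpyrrolidine (ring stereocentres as in 13) | CC1(CC[C@]2(C)C(=[N+]3C(C)CCC3C)C[C@H]2c2c(OCOC)cc(OC)cc2OC)OCCO1.[O-]S(=O)(=O)C(F)(F)F | intermediate (not isolated)
13 | (2S,3S)-3-[2,4-dimethoxy-6-(methoxymethoxy)phenyl]-2-methyl-2-[2-(2-methyl-1,3-dioxolan-2-yl)ethyl]cyclobutan-1-one (aryl cis to methyl) | CC1(CC[C@]2(C)C(=O)C[C@H]2c2c(OCOC)cc(OC)cc2OC)OCCO1 | intermediate
14 | N'-{(2S,3R)-3-[2,4-dimethoxy-6-(methoxymethoxy)phenyl]-2-methyl-2-[2-(2-methyl-1,3-dioxolan-2-yl)ethyl]cyclobutylidene}-4-methylbenzenesulfonohydrazide (C=N geometry not fixed; sulfonamide expected on the CH2 side) | CC1(CC[C@]2(C)C(=NNS(=O)(=O)c3ccc(C)cc3)C[C@H]2c2c(OCOC)cc(OC)cc2OC)OCCO1 | intermediate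
15 | cyclobutenyllithium of 16 (lithium on the alkene carbon next to the quaternary carbon; stereocentres as in 16) | CC1(CC[C@]2(C)C([Li])=C[C@H]2c2c(OCOC)cc(OC)cc2OC)OCCO1 | intermediate (not isolated)
16 | 2-{2-[(1R,4R)-4-[2,4-dimethoxy-6-(methoxymethoxy)phenyl]-1-methylcyclobut-2-en-1-yl]ethyl}-2-methyl-1,3-dioxolane | CC1(CC[C@]2(C)C=C[C@H]2c2c(OCOC)cc(OC)cc2OC)OCCO1 | intermediate
17 | 4-{(1R,4R)-4-[2,4-dimethoxy-6-(methoxymethoxy)phenyl]-1-methylcyclobut-2-en-1-yl}butan-2-one | CC(=O)CC[C@]1(C)C=C[C@H]1c1c(OCOC)cc(OC)cc1OC | intermediate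
18 | (3R,4R)-3-[2,4-dimethoxy-6-(methoxymethoxy)phenyl]-4-methyl-4-(3-methylbut-3-en-1-yl)cyclobut-1-ene | C=C(C)CC[C@]1(C)C=C[C@H]1c1c(OCOC)cc(OC)cc1OC | intermediate
19 | (3R,4R)-3-[2,4-dimethoxy-6-(methoxymethoxy)phenyl]-4-ethenyl-1,4-dimethylcyclohex-1-ene | C=C[C@@]1(C)CCC(C)=C[C@H]1c1c(OCOC)cc(OC)cc1OC | intermediate
20 | 2-[(1R,6R)-6-ethenyl-3,6-dimethylcyclohex-2-en-1-yl]-3,5-dimethoxyphenol | C=C[C@@]1(C)CCC(C)=C[C@H]1c1c(O)cc(OC)cc1OC | intermediate
21 | 3-[(1R,6R)-6-ethenyl-3,6-dimethylcyclohex-2-en-1-yl]-2-hydroxy-4,6-dimethoxybenzaldehyde | C=C[C@@]1(C)CCC(C)=C[C@H]1c1c(O)c(C=O)c(OC)cc1OC | intermediate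
22 | 2-[(1R,6R)-6-ethenyl-3,6-dimethylcyclohex-2-en-1-yl]-6-formyl-3,5-dimethoxyphenyl (triphenylphosphoranylidene)acetate | C=C[C@@]1(C)CCC(C)=C[C@H]1c1c(OC(=O)C=P(c2ccccc2)(c2ccccc2)c2ccccc2)c(C=O)c(OC)cc1OC | intermediate (not isolated)
23 | 8-[(1R,6R)-6-ethenyl-3,6-dimethylcyclohex-2-en-1-yl]-5,7-dimethoxy-2H-chromen-2-one | C=C[C@@]1(C)CCC(C)=C[C@H]1c1c(OC)cc(OC)c2ccc(=O)oc12 | intermediate
24 | 5,7-dimethoxy-2H-chromen-2-one (5,7-dimethoxycoumarin) | COc1cc(OC)c2ccc(=O)oc2c1 | starting material
25 | 8-iodo-5,7-dimethoxy-2H-chromen-2-one | COc1cc(OC)c2ccc(=O)oc2c1I | intermediate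
26 | 8-[(E)-2-[(1R,2R)-2-(5,7-dimethoxy-2-oxo-2H-chromen-8-yl)-1,4-dimethylcyclohex-3-en-1-yl]ethenyl]-5,7-dimethoxy-2H-chromen-2-one (coumarinyl cis to styryl) | COc1cc(OC)c2ccc(=O)oc2c1/C=C/[C@@]1(C)CCC(C)=C[C@H]1c1c(OC)cc(OC)c2ccc(=O)oc12 | target

## Step count and risks

Total step count: 16. Longest linear sequence: 13 steps (from 1: steps 1, 2, 4, 6 to 14, 16).

Steps most likely to fail:

1. Step 6. The cationic keteniminium salt (or its O-triflyl precursor) may attack the free ring positions of the trioxygenated arene instead of the alkene, the alkene geometry may leak through a long-lived benzylic cation, and the auxiliary may discriminate the alkene faces insufficiently. Fallback, setting out from 8: thermal [2+2] with dichloroketene (Cl3CCOCl, Zn(Cu), Et2O), a neutral ketene that spares the arene and adds stereospecifically, should give racemic 2,2-dichloro-3-[2,4-dimethoxy-6-(methoxymethoxy)phenyl]-4-methyl-4-[2-(2-methyl-1,3-dioxolan-2-yl)ethyl]cyclobutan-1-one F1. Reductive dechlorination (Zn, NH4Cl, MeOH) gives the racemic ketone F2, which is resolved by preparative chromatography on a chiral stationary phase; the (2S,3S) enantiomer is 13, where the route is rejoined.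

2. Step 11. Ruthenium may load on the alkene carbon beside C1 (or on the neopentyl vinyl group of a ring-opened triene) and close the five-membered ring, closure onto the gem-disubstituted alkene may stall under ethylene, and the cyclobutene may oligomerise or open thermally before the catalyst engages it. Fallback, setting out from ketone 17: ring-opening cross-metathesis with ethylene using the first-generation Grubbs catalyst RuCl2(PCy3)2(=CHPh) gives (5R,6R)-6-[2,4-dimethoxy-6-(methoxymethoxy)phenyl]-5-ethenyl-5-methyloct-7-en-2-one F3. One equivalent of the molybdenum imido alkylidene Mo(=CHCMe2Ph)(=N-2,6-i-Pr2C6H3)[OCMe(CF3)2]2 (benzene, 20 °C) then undergoes olefin metathesis at the less hindered vinyl group on C6 followed by intramolecular carbonyl olefination of the methyl ketone, so that C4=C5 is formed from the ketone and the route is rejoined at 19.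

3. Step 16. Migratory insertion of the di-ortho-substituted arylpalladium species into the vinyl group on the quaternary carbon may be slow, so that proto-deiodination of 25 and catalyst decomposition win. Fallback, setting out from 25 and 23: Suzuki–Miyaura vinylation of 25 (CH2=CHBF3K, PdCl2(dppf), Et3N, n-PrOH, 80 °C) gives 8-ethenyl-5,7-dimethoxy-2H-chromen-2-one F4. Cross-metathesis of F4 with the vinyl group of 23 (second-generation Hoveyda–Grubbs catalyst RuCl2(H2IMes)(=CH-C6H4-2-O-i-Pr), CH2Cl2, 40 °C; the trisubstituted ring alkene is inert) gives the (E)-alkene 26 directly.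

## Further compounds

F1 | step 6 | racemic 2,2-dichloro-3-[2,4-dimethoxy-6-(methoxymethoxy)phenyl]-4-methyl-4-[2-(2-methyl-1,3-dioxolan-2-yl)ethyl]cyclobutan-1-one (aryl cis to methyl; both enantiomers) | CC1(CC[C@]2(C)C(=O)C(Cl)(Cl)[C@H]2c2c(OCOC)cc(OC)cc2OC)OCCO1.CC1(CC[C@@]2(C)C(=O)C(Cl)(Cl)[C@@H]2c2c(OCOC)cc(OC)cc2OC)OCCO1
F2 | step 6 | racemic 3-[2,4-dimethoxy-6-(methoxymethoxy)phenyl]-2-methyl-2-[2-(2-methyl-1,3-dioxolan-2-yl)ethyl]cyclobutan-1-one (aryl cis to methyl; both enantiomers) | CC1(CC[C@]2(C)C(=O)C[C@H]2c2c(OCOC)cc(OC)cc2OC)OCCO1.CC1(CC[C@@]2(C)C(=O)C[C@@H]2c2c(OCOC)cc(OC)cc2OC)OCCO1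
F3 | step 11 | (5R,6R)-6-[2,4-dimethoxy-6-(methoxymethoxy)phenyl]-5-ethenyl-5-methyloct-7-en-2-one | CC(=O)CC[C@](C)(C=C)[C@@H](C=C)c1c(OCOC)cc(OC)cc1OC
F4 | step 16 | 8-ethenyl-5,7-dimethoxy-2H-chromen-2-one | C=Cc1c(OC)cc(OC)c2ccc(=O)oc12
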